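Each L formed takes one G and each G comes from Q. In the proposed scheme (X over Z gives D, D with G over J gives L, Q dissolves to G, two X give E), the Q charged therefore equals L formed plus G dissolved plus Q still solid, at each moment.

| flask | X | Q | Z | J | remark | time |
|---|---|---|---|---|---|---|
| grey | 23 mM | 25.3 mM | 23 µM | 23 µM | the very flask that is asked about, followed so far |  |
| blue | 23 mM | 38 mM | 23 µM | 23 µM | run made earlier |  |
| flask | 23 mM | 25.3 mM | 23 µM | 23 µM |  | 6.0 d |

| run | time / d | L / % | X / % |
|---|---|---|---|
| grey | 0.833 | 22 | 16 |
| grey | 1.67 | 53 | 1 |
| grey | 2.50 | 73 | 0 |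
| grey | 3.00 | 78 | 0 |
| blue | 1.04 | 31 | 10 |
| blue | 2.00 | 63 | 0 |
| blue | 3.00 | 83 | 1 |
| blue | 4.00 | 93 | 0 |

(readings scatter by 2 percentage points)

1. L at 6.0 d, in percent of the X charged
2. concentration of G in solution at 6.0 d, in percent of saturation

- percentages count the X that a species holds: one E counts as two
- solid, in amounts per volume of the solution: Q
- what may be going on: X + Z -> Z + D; G + J + D -> J + L; Q <-> G; 2 X -> E
- at the start none of Q is in solution

Dividing that balance by the X charged gives 110% for the grey flask. This ratio, the Q allowance a, caps L in percent of X, which is the limiting-reagent test.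

The X column comes first: at 1.67 d the grey run shows X at 1% but L at 53%, so 46.0% of the X charged sits in D and E and L comes later. In the L columns, grey reads 78% at 3.00 d against blue's 83%, a gap of 5 percentage points with 2 points on each reading. Blue then reads 93% at 4.00 d, under the grey a, so this reckoning expects grey L near that reading. The balance then leaves 3.91 mM as G and solid Q together; it gives no saturation.

The forecast gives 92.5% and 60%: “G is then about 17 against saturation of about 30, so sat ≈ 60%”.

The flask gives 90.9% and 36.5%.

    X + Z → Z + D (k = 57.2 /M/min)
    G + J + D → J + L (k = 3490 /M²/min)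
    Q ⇌ G, rate k3*(cs3 - [G]) while solid is left; crystals form when [G] > cs3 (solubility = 12.0 mM, k = 0.00144 /min)
    2 X → E (k = 0.00439 /M/min)

L stands under a, and the path from two X to E is the main reason it ends short of the X charged: the flask gives 90.9% with that path and 96.3% with it struck out. The balance then leaves 4.38 mM of G at 6.0 d, and over the saturation of 12 mM that is 36.5%. The forecast set 17 over 30 in percent of X, where saturation stands at 52.2% of X.

In the neighbour flask with 10 mM of Q, the allowance is 43.5%, so Q should cap L there. The computed L is 43.5%, with 49.6% left as D.

The runs were generated by integration with made-up constants.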